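No constant of this chemistry is given, so what it can do has to be read from the two earlier runs.

| flask | substrate | partner | free catalyst | remark | time |
|---|---|---|---|---|---|
| Saturday's | 0.10 M | 0.11 M | 0.51 mM (in portions, 2) | run made earlier; portions every 6.0 min |  |
| Thursday's | 0.10 M | 0.11 M | 3.6 mM (in portions, 2) | run made earlier; portions every 6.0 min |  |
| ash | 0.10 M | 0.110 M | 1.0 mM (in portions, 2) | the portions of free catalyst follow each other after 6.0 min, the first at the start | 2.5 h |
| elm | 0.10 M | 0.110 M | 4.0 mM | everything together at the start | 1.5 h |

| run | time / min | product / % | substrate / % |
|---|---|---|---|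
| Saturday's | 6.00 | 2.5 | 97.4 |
| Saturday's | 15.0 | 8.8 | 91.4 |
| Saturday's | 30.0 | 18.6 | 80.4 |
| Saturday's | 80.0 | 42.5 | 57.3 |
| Thursday's | 10.0 | 30.6 | 68.9 |
| Thursday's | 25.0 | 64.4 | 35.2 |
| Thursday's | 50.0 | 87.0 | 13.3 |
| Thursday's | 80.0 | 95.1 | 4.2 |

(standard deviation of a reading: 0.3 percentage points)

- the earlier runs were read with a standard deviation of 0.3 percentage points

1. the winner by amount of product, in percent of the substrate charged; "neither" if no more than 2 percentage points parts them (ash / elm / neither)
2. how much product is there at the end, in percent of the substrate charged: ash
3. how much product is there at the end, in percent of the substrate charged: elm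

Substrate is the limiting reagent, its 0.10 M lying below the 0.110 M of partner, so its balance carries the question. If a given catalyst charge removes a fixed fraction of the substrate per minute (pseudo-first-order), then the natural logarithm of substrate charged over substrate left, here called the turnover exponent, grows with catalyst charge times time, and the fraction left is e to the minus that exponent. Thursday's run reached an exponent of 3.17 at 80.0 min, against 1.04 at 25.0 min: a factor of 3.05 in exponent on a factor of 3.20 in time, which is close to proportional. Saturday's run reached 0.557 at 80.0 min. One number is not quite enough, though, since the exponents stand at a ratio of 5.69 while the charges stand at 7.06, so the dilute run gives more exponent per unit of charge and time.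

The gap of 6.0 min between portions is short against the 2.5 h of ash, so this reckoning counts the whole charge from the start. Scaled from Thursday's run, elm gets 3.96, which means 98.1 % product. Ash gets 1.65 from Thursday's run and 2.05 from Saturday's, so 80.8 % to 87.1 %. Its charge lies between those of the two runs, so this reckoning takes the middle exponent, 84.3 %, and elm leads by well over the margin.

The forecast names elm, with 83.5 % for ash and 97 % for elm, on the ground of “catalyst loss second order in catalyst”.

The simulation gives 83.7 % for ash and 98.2 % for elm, so elm wins.

    partner + free catalyst ⇌ catalyst intermediate A (K = 16.0 L mol⁻¹, k = 12.7 L mol⁻¹ s⁻¹)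
    catalyst intermediate A → catalyst intermediate B (k = 2.32 s⁻¹)
    catalyst intermediate B ⇌ by-product + catalyst intermediate C (K = 0.0837 M, k = 11.9 s⁻¹)
    substrate + catalyst intermediate C ⇌ catalyst intermediate D (K = 4.01 L mol⁻¹, k = 7.80 L mol⁻¹ s⁻¹)
    catalyst intermediate D → free catalyst + product (k = 0.101 s⁻¹)

The substrate left in elm gives an exponent of 4.03, against the 3.96 reckoned, and the substrate left in ash gives 1.82, which lies between the 1.65 and 2.05 reckoned for it. The largest single effect in elm's yield is the catalyst concentration: the simulated run of elm at the concentration of ash gives 69.0 % instead of 98.2 %. Read as substrate spent, that simulated 69.0 % is a turnover exponent of 1.17, so a factor of 4.00 in charge over the same time brings a factor of 3.44 in exponent.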